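## Analysis of the target

The target 17 is methyl (5E,7E,12S,14Z)-10-chloro-12-hydroxy-9-oxoprosta-5,7,10,14-tetraenoate. Prostanoid numbering is used for all intermediates: ester carbon C1, ring C8–C12, ketone C9, chlorine on C10, carbinol C12, octenyl chain C13–C20. The core is one cyclopentenone ring that is cross-conjugated: the ring enone C9/C10=C11 carries chlorine on its α-carbon, and the exocyclic alkene C8=C7 runs on into the C5=C6 alkene of the ester chain. The only stereocentre is the fully substituted carbinol C12 (S). Nothing else in the molecule can relay its configuration, so it must come from reagent control; all other stereochemistry is alkene geometry (5E, 7E, 14Z). The dienone is a strong Michael acceptor toward soft nucleophiles and base. The C12 oxygen is β to the C9 ketone, which is harmless while C8 is an alkene carbon but is a retro-aldol liability in any intermediate with enol or C–H character at C8. The skipped 14Z alkene is exposed to electrophilic halogen and to isomerisation. The strategy rests on one observation: C9, C10, C11 and C12 together with C8 and C7 are the six carbons of a para-quinol, a dearomatised 4-alkylphenol, with C12 the prochiral carbinol carbon and C7 next to the ketone C9. Moving the C9 acyl carbon from C7 to C8 contracts that ring to the cyclopentenone and leaves C7 outside the ring as the first carbon of the dienyl chain.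

## Retrosynthetic reasoning

17 from 16. The two differ only in the geometry at C7=C8. In 17 the chain points away from the C9 carbonyl oxygen, which should be the more stable arrangement, so this geometry is left to a thermodynamic equilibration at the very end. The steps before it then need not control it.

16 from 12 and 14, through 15. The C6–C7 bond is cut between two sp2 carbons. C7 leaves the key step as an enolised formyl carbon, so it is a latent vinyl electrophile (enol triflate 12), and C6 comes as the (E)-alkenylboronate 14, one step from 13. Cutting here instead of at C7=C8 (aldol condensation) avoids enolate chemistry at C8 next to an acyloxy-bearing carbon. In the forward sense the ester on O12 is hydrolysed first (15), so that the palladium catalyst never meets an allylic ester, and the coupling must proceed with retention at both alkenes.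

12 from 11. Sulfonylation of the enol oxygen. This also locks C8 as a fully substituted alkene carbon, after which O12 can be unmasked safely.

11 from 9, through 10. This is the key disconnection. In the reverse sense C7 is reconnected to C9 and the C8–C9 bond is cut, which re-expands the cyclopentenone to the six-membered epoxy ketone 9. No other cut reveals the symmetric six-carbon ring. The gain is that C7 is delivered at the aldehyde oxidation level with chlorine and C12 already in place. The forward reaction must open the epoxide at C8 and move the acyl carbon C9 from C7 to C8, and nothing else. For that reason O12 carries a trifluoroacetyl group, the poorest oxygen donor and weakest carbonyl nucleophile among simple esters, so that neither a shift of a C12 substituent nor participation by the ester can compete.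

9 from 8 from 7. Acylation of O12 and α-chlorination of the one enone arm that 7 still has. Chlorine goes in here, before the cyclopentenone and the diene exist, because at this stage a nucleophile-triggered chlorination has only one enone to address.

7 from 6. Removing the epoxide oxygen reveals the achiral quinol 6, whose two enone arms are enantiotopic. The forward reaction is a hydroxyl-directed nucleophilic mono-epoxidation under chiral-reagent control. It must pick one arm (this sets C12) and the face syn to the hydroxyl.

6 from 5. The C12–O bond is cut and the ring rearomatised. Forward, this is an oxidative dearomatisation of the 4-alkylphenol in an aqueous medium.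

5 from 2 and 3, through 4; 2 from 1. The C14=C15 alkene is cut by a Wittig disconnection. A non-stabilised ylide gives the Z geometry, and the phenol needs no protecting group because it travels as the phenoxide.

## Alternatives that were turned down

Alternative 1: The C8–C12 ring bond is cut and the ring unfolded to a furan, {5-[(2Z)-oct-2-en-1-yl]furan-2-yl}methanol A1. The furan carbons become C9–C12 and the hydroxymethyl carbon becomes C8. Forward, a chiral Brønsted acid (a BINOL-derived N-triflylphosphoramide) in wet solvent would ionise the carbinol, and water would attack the furan carbon that bears the octenyl group. The ring would open to a hydroxypentadienyl cation, and a conrotatory four-electron closure would make C8–C12, giving (4R)-4-hydroxy-4-[(2Z)-oct-2-en-1-yl]cyclopent-2-en-1-one A2 (Piancatelli rearrangement).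
- For: it is the shortest way to the ring, and on step count it beats the chosen route.
- Against: the carbinol of A1 is primary, so the furfuryl cation that starts the cascade is poorly stabilised. Such substrates need forcing conditions, under which an uncatalysed racemic pathway runs alongside.
- Against: the only stereocentre forms in the electrocyclisation, and its other terminus C8 carries two hydrogens. Only ion pairing with the chiral anion can bias the sense of rotation, and an oxygen version of this rearrangement that makes a quaternary carbinol enantioselectively is not established.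
- Against: A2 still lacks chlorine and C7. The chlorination meets the same C14=C15 problem as here, and C7 would have to be attached by an aldol condensation that gives mixed C7=C8 geometry.
- Comparison: the chosen route is longer, but it takes its enantioselectivity from a reagent delivered by the substrate hydroxyl to a well-defined enone, and it has C7 on the ring from the start.

Alternative 2: The C9–C10 bond is cut, opening the ring to an aldehyde (C9) and one of two identical alkynes on the carbinol carbon, 3-[(triethylsilyl)oxy]-5-(trimethylsilyl)-3-[(trimethylsilyl)ethynyl]pent-4-ynal A3. Forward, [Rh(Tol-BINAP)]BF4 (with the ligand antipode that gives the (4R) product), a cationic monovalent rhodium complex, would add the aldehyde C–H bond across one of the two enantiotopic alkynes. This closes the cyclopentenone and sets C12 in (4R)-4-[(triethylsilyl)oxy]-2-(trimethylsilyl)-4-[(trimethylsilyl)ethynyl]cyclopent-2-en-1-one A4.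
- For: catalytic desymmetrisation of 4-alkynals by this catalyst type has close precedent. The enantio-determining step therefore stands on firmer ground than my epoxidation, and that point goes to the alternative. The silyl group on C10 is a handle for chlorine.
- Against: symmetry forces two identical alkynes, and the one left on C12 is attached directly. The target needs a methylene at C13 and the Z alkene one bond further out, which means desilylation, anti-Markovnikov hydration and a Wittig reaction on a β-silyloxy ketone.
- Against: C8 is a bare methylene that must still be joined to C7, silicon must be exchanged for chlorine, and A3 is a β-silyloxy aldehyde prone to elimination.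
- Comparison: most of the work comes after the key step. The chosen route carries the intact octenyl chain from its first C–C bond and gets C7 from the ring itself.

Alternative 3: Both bonds to C9 are cut and C9 is supplied as carbon monoxide. The precursor is the acyclic methyl (5E,7E,9R,11Z)-9-[(Z)-2-iodoethenyl]-9-[(triethylsilyl)oxy]heptadeca-5,7,11-trienoate A5. Forward, Pd(PPh3)4, CO and Et3N would give an acylpalladium species at C9. It would add 5-exo to the C8 end of the diene arm and lose hydride from C8, forming methyl (5E,7E,12S,14Z)-9-oxo-12-[(triethylsilyl)oxy]prosta-5,7,10,14-tetraenoate A6.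
- For: ring, ketone and exocyclic alkene arise in one operation with the whole skeleton in place. On convergence it is the strongest of the four.
- Against: the stereochemical problem is only moved. A5 is an acyclic tertiary carbinol with three different unsaturated arms, and no reliable enantioselective assembly of it is apparent.
- Against: the π-allyl intermediate can also lose hydride from C4 or be captured, so the position and geometry of the diene are not secured.
- Against: A6 has no chlorine. C10 would have to be chlorinated last, on a cross-conjugated dienone that carries three other alkenes.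
- Comparison: the chosen route derives C12 from an achiral, symmetric precursor and places chlorine before any of the sensitive unsaturation exists.

Key step: step 7

Remark on the chemistry: the sense of induction of the tartrate-mediated epoxidation (step 4) cannot be derived beforehand. The diisopropyl tartrate antipode that furnishes 7 is the one to be used.

## Route

Step 1
Reactants: 1 4-(2-bromoethyl)phenol
Product: 2 [2-(4-hydroxyphenyl)ethyl]triphenylphosphonium bromide
Conditions: PPh3 (1.1 equiv), toluene, reflux
Reagents that add atoms: triphenylphosphine, c1ccc(cc1)P(c1ccccc1)c1ccccc1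
Why: SN2 alkylation of the phosphine by the primary bromide (phosphonium salt formation); the phenol is inert under neutral conditions and the salt separates from the hot solvent.

Step 2
Reactants: 2 [2-(4-hydroxyphenyl)ethyl]triphenylphosphonium bromide; 3 hexanal
Product: 5 4-[(2Z)-oct-2-en-1-yl]phenol, via phenolate ylide 4 (not isolated)
Conditions: NaN(SiMe3)2 (2.1 equiv), THF, 0 °C; then 3, −78 → 25 °C; aq. NH4Cl
Reagents that add atoms: none
Why: Wittig olefination with a non-stabilised ylide under lithium-free conditions: the first equivalent of base makes the phenoxide, the second the ylide, and the kinetically formed cis-oxaphosphetane collapses to the Z alkene C14=C15. Any minor E isomer can be removed on AgNO3-impregnated silica.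

Step 3
Reactants: 5 4-[(2Z)-oct-2-en-1-yl]phenol
Product: 6 4-hydroxy-4-[(2Z)-oct-2-en-1-yl]cyclohexa-2,5-dien-1-one
Conditions: PhI(OAc)2 (1.1 equiv), MeCN/H2O 3:1, 0 °C
Reagents that add atoms: water, O
Why: Oxidative dearomatisation with a trivalent iodine reagent: the phenol is bound to iodine and water attacks the para carbon as iodobenzene leaves, the standard route from 4-alkylphenols to para-quinols. The isolated alkene is far less nucleophilic than the phenol, and its capture of the ring carbon would need a three- or four-membered ring.

Step 4
Reactants: 6 4-hydroxy-4-[(2Z)-oct-2-en-1-yl]cyclohexa-2,5-dien-1-one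
Product: 7 (1S,5S,6R)-5-hydroxy-5-[(2Z)-oct-2-en-1-yl]-7-oxabicyclo[4.1.0]hept-3-en-2-one
Conditions: Ph3COOH (1.1 equiv), NaN(SiMe3)2 (2.2 equiv), diisopropyl tartrate (1.1 equiv, antipode giving the (1S,5S,6R) product), 4 Å MS, toluene, −60 °C; aq. NH4Cl
Reagents that add atoms: trityl hydroperoxide, OOC(c1ccccc1)(c1ccccc1)c1ccccc1
Why: Proposed new method: the sodium alkoxide of 6, the sodium tartrate and the sodium trityl peroxide should share one aggregate, so that the peroxide adds to the β-carbon of one enone arm on the face of the alkoxide and the enolate closes the epoxide (Weitz–Scheffer sequence); the epoxide is thus set syn to the hydroxyl by intramolecular delivery and C12 is set by the tartrate, which must choose between the two enantiotopic arms. The closest known reactions are the tartrate-mediated nucleophilic epoxidation of hydroxyl-bearing quinone monoketals and the hydroxyl-directed syn epoxidation of para-quinols with achiral alkaline peroxides; joining them into a desymmetrisation of a free quinol is the untested part. One equivalent of the bulky peroxide at low temperature is meant to stop at the mono-epoxide.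

Step 5
Reactants: 7 (1S,5S,6R)-5-hydroxy-5-[(2Z)-oct-2-en-1-yl]-7-oxabicyclo[4.1.0]hept-3-en-2-one
Product: 8 (1S,5S,6R)-3-chloro-5-hydroxy-5-[(2Z)-oct-2-en-1-yl]-7-oxabicyclo[4.1.0]hept-3-en-2-one
Conditions: PhICl2 (1.1 equiv), pyridine (3 equiv), CH2Cl2, 0 °C, dark
Reagents that add atoms: (dichloroiodo)benzene, ClI(Cl)c1ccccc1
Why: Nucleophile-triggered α-chlorination of an enone: pyridine (or chloride) adds to C11, the enolate takes Cl+ at C10 from PhICl2 and E1cB loss of the nucleophile restores the enone; 7 has only one enone left, so the position is unambiguous. Electrophilic chlorine tempered by pyridine at 0 °C in the dark should be too unreactive for ionic or radical addition to the isolated C14=C15 alkene.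

Step 6
Reactants: 8 (1S,5S,6R)-3-chloro-5-hydroxy-5-[(2Z)-oct-2-en-1-yl]-7-oxabicyclo[4.1.0]hept-3-en-2-one
Product: 9 (1S,5S,6R)-3-chloro-5-[(2Z)-oct-2-en-1-yl]-5-(trifluoroacetoxy)-7-oxabicyclo[4.1.0]hept-3-en-2-one (epoxide cis to the ester oxygen)
Conditions: (CF3CO)2O (1.5 equiv), pyridine (3 equiv), CH2Cl2, 0 °C
Reagents that add atoms: trifluoroacetic anhydride, O=C(OC(=O)C(F)(F)F)C(F)(F)F
Why: Acylation of the hindered tertiary alcohol by the very reactive anhydride through N-trifluoroacetylpyridinium; no stereocentre is touched. The trifluoroacetate is chosen because it is the poorest oxygen donor and weakest carbonyl nucleophile among simple esters, has no alkylating carbon, and comes off with aqueous carbonate.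

Step 7
Reactants: 9 (1S,5S,6R)-3-chloro-5-[(2Z)-oct-2-en-1-yl]-5-(trifluoroacetoxy)-7-oxabicyclo[4.1.0]hept-3-en-2-one
Product: 11 (4S,5Z)-2-chloro-5-(hydroxymethylidene)-4-[(2Z)-oct-2-en-1-yl]-4-(trifluoroacetoxy)cyclopent-2-en-1-one, via formyl ketone 10 (not isolated)
Conditions: BF3·OEt2 (1.5 equiv), CH2Cl2, −20 → 20 °C; pH 7 buffer
Reagents that add atoms: none
Why: BF3 binds the epoxide oxygen and the C8–O bond, the one remote from the carbonyl, lengthens; as positive charge builds at C8 the acyl carbon C9 moves from C7 to C8 on the face opposite the departing oxygen, which stays on C7 and becomes the formyl oxygen, so the C8–C9 bond forms as the C7–C9 bond breaks. This is the Lewis-acid rearrangement of cyclic α,β-epoxy ketones to 2-formylcycloalkanones by 1,2-acyl shift, used here on an epoxycyclohexenone whose migration terminus is secondary. The cyclopentenone ring (C8–C9–C10–C11–C12) is not closed by a cyclisation; it arises by contraction of the six-membered ring through the 1,2-shift. No lasting stereocentre is made: C8 forms with the formyl group cis to the ester in 10 and is flattened when 10 tautomerises to the chelated enol 11, and C12 is a spectator. The step needs acyl migration to beat hydride shift from C7 (which would give a 1,3-dione), shift of C13 or C11 from C12 (a semipinacol path, for which C13 is well aligned anti to the breaking C8–O bond), and capture of C8 by the ester carbonyl or by fluoride. The trifluoroacetyl group answers the outlets that involve C12: its oxygen is too poor a donor to stabilise a cation at C12, and its carbonyl is too weak a nucleophile to open the epoxide, which it could not reach from the syn face in any case. Acyl over hydride is the usual preference in this reaction class because the carbonyl carbon can bridge C7 and C8, and the product is drained into the enol, which cannot lose the ester without forming a cyclopentadienone.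

Step 8
Reactants: 11 (4S,5Z)-2-chloro-5-(hydroxymethylidene)-4-[(2Z)-oct-2-en-1-yl]-4-(trifluoroacetoxy)cyclopent-2-en-1-one
Product: 12 (4S,5Z)-2-chloro-4-[(2Z)-oct-2-en-1-yl]-4-(trifluoroacetoxy)-5-{[(trifluoromethanesulfonyl)oxy]methylidene}cyclopent-2-en-1-one
Conditions: Tf2O (1.1 equiv), i-Pr2NEt (1.3 equiv), CH2Cl2, −78 °C
Reagents that add atoms: trifluoromethanesulfonic anhydride, O=S(=O)(OS(=O)(=O)C(F)(F)F)C(F)(F)F
Why: O-sulfonylation of the ammonium enolate of a 1,3-dicarbonyl compound at the formyl-derived oxygen; the chelate-like shape of the ion pair should place the triflate syn to the C9 carbonyl (5Z), but this geometry is not critical because step 11 equilibrates it. From here C8 is a fully substituted alkene carbon, so O12 can be unmasked without a retro-aldol outlet.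

Step 9
Reactants: 13 methyl hex-5-ynoate
Product: 14 methyl (5E)-6-(4,4,5,5-tetramethyl-1,3,2-dioxaborolan-2-yl)hex-5-enoate
Conditions: pinacolborane (1.2 equiv), Cy2BH (10 mol%), THF, 25 °C
Reagents that add atoms: pinacolborane, CC1(C)OBOC1(C)C
Why: Hydroboration of the terminal alkyne: dicyclohexylborane adds syn with boron on the terminal carbon and hands the alkenyl group to pinacolborane, regenerating the dialkylborane, which fixes the 5E geometry. The methyl ester is inert to dialkylboranes at room temperature.

Step 10
Reactants: 12 (4S,5Z)-2-chloro-4-[(2Z)-oct-2-en-1-yl]-4-(trifluoroacetoxy)-5-{[(trifluoromethanesulfonyl)oxy]methylidene}cyclopent-2-en-1-one; 14 methyl (5E)-6-(4,4,5,5-tetramethyl-1,3,2-dioxaborolan-2-yl)hex-5-enoate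
Product: 16 methyl (5E,7Z,12S,14Z)-10-chloro-12-hydroxy-9-oxoprosta-5,7,10,14-tetraenoate, via hydroxy triflate 15 (not isolated)
Conditions: K2CO3 (3 equiv), THF/H2O 4:1, 0 °C; then 14 (1.3 equiv), Pd(PPh3)4 (5 mol%), 25 °C
Reagents that add atoms: none
Why: Aqueous carbonate first hydrolyses the trifluoroacetate, so that no allylic ester is present when zerovalent palladium is added (no Tsuji–Trost ionisation at C12); Suzuki–Miyaura coupling then joins C7 to C6 with retention at both alkenes. The vinylogous acyl triflate undergoes oxidative addition far faster than the C10–Cl bond.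

Step 11
Reactants: 16 methyl (5E,7Z,12S,14Z)-10-chloro-12-hydroxy-9-oxoprosta-5,7,10,14-tetraenoate
Product: 17 methyl (5E,7E,12S,14Z)-10-chloro-12-hydroxy-9-oxoprosta-5,7,10,14-tetraenoate
Conditions: I2 (5 mol%), CH2Cl2, 25 °C, daylight; aq. Na2S2O3; HPLC
Reagents that add atoms: none
Why: Reversible addition of iodine atoms to the conjugated dienone gives a delocalised radical in which the C7–C8 and C5–C6 bonds rotate, so the mixture should settle at the thermodynamic isomer, expected to be 5E,7E with the chain turned away from the C9 carbonyl oxygen. The isolated 14Z alkene gives no stabilised radical and should be left alone at catalytic loading.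

## Compound list

1 | 4-(2-bromoethyl)phenol | Oc1ccc(CCBr)cc1 | starting material
2 | [2-(4-hydroxyphenyl)ethyl]triphenylphosphonium bromide | [Br-].Oc1ccc(CC[P+](c2ccccc2)(c2ccccc2)c2ccccc2)cc1 | intermediate
3 | hexanal | CCCCCC=O | starting material
4 | sodium 4-[2-(triphenyl-λ5-phosphanylidene)ethyl]phenolate | [Na+].[O-]c1ccc(CC=P(c2ccccc2)(c2ccccc2)c2ccccc2)cc1 | intermediate (not isolated)
5 | 4-[(2Z)-oct-2-en-1-yl]phenol | CCCCC/C=C\Cc1ccc(O)cc1 | intermediate
6 | 4-hydroxy-4-[(2Z)-oct-2-en-1-yl]cyclohexa-2,5-dien-1-one | CCCCC/C=C\CC1(O)C=CC(=O)C=C1 | intermediate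
7 | (1S,5S,6R)-5-hydroxy-5-[(2Z)-oct-2-en-1-yl]-7-oxabicyclo[4.1.0]hept-3-en-2-one | CCCCC/C=C\C[C@]1(O)C=CC(=O)[C@H]2O[C@@H]12 | intermediate
8 | (1S,5S,6R)-3-chloro-5-hydroxy-5-[(2Z)-oct-2-en-1-yl]-7-oxabicyclo[4.1.0]hept-3-en-2-one | CCCCC/C=C\C[C@]1(O)C=C(Cl)C(=O)[C@H]2O[C@@H]12 | intermediate
9 | (1S,5S,6R)-3-chloro-5-[(2Z)-oct-2-en-1-yl]-5-(trifluoroacetoxy)-7-oxabicyclo[4.1.0]hept-3-en-2-one | CCCCC/C=C\C[C@]1(OC(=O)C(F)(F)F)C=C(Cl)C(=O)[C@H]2O[C@@H]12 | intermediate (precursor of the key step)
10 | (4R,5R)-2-chloro-5-formyl-4-[(2Z)-oct-2-en-1-yl]-4-(trifluoroacetoxy)cyclopent-2-en-1-one (formyl cis to the ester; C4 arranged as in 9 and 11) | CCCCC/C=C\C[C@]1(OC(=O)C(F)(F)F)C=C(Cl)C(=O)[C@H]1C=O | intermediate (not isolated)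
11 | (4S,5Z)-2-chloro-5-(hydroxymethylidene)-4-[(2Z)-oct-2-en-1-yl]-4-(trifluoroacetoxy)cyclopent-2-en-1-one | CCCCC/C=C\C[C@]1(OC(=O)C(F)(F)F)C=C(Cl)C(=O)/C1=C\O | intermediate (product of the key step)
12 | (4S,5Z)-2-chloro-4-[(2Z)-oct-2-en-1-yl]-4-(trifluoroacetoxy)-5-{[(trifluoromethanesulfonyl)oxy]methylidene}cyclopent-2-en-1-one | CCCCC/C=C\C[C@]1(OC(=O)C(F)(F)F)C=C(Cl)C(=O)/C1=C\OS(=O)(=O)C(F)(F)F | intermediate
13 | methyl hex-5-ynoate | COC(=O)CCCC#C | starting material
14 | methyl (5E)-6-(4,4,5,5-tetramethyl-1,3,2-dioxaborolan-2-yl)hex-5-enoate | COC(=O)CCC/C=C/B1OC(C)(C)C(C)(C)O1 | intermediate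
15 | (4S,5Z)-2-chloro-4-hydroxy-4-[(2Z)-oct-2-en-1-yl]-5-{[(trifluoromethanesulfonyl)oxy]methylidene}cyclopent-2-en-1-one | CCCCC/C=C\C[C@]1(O)C=C(Cl)C(=O)/C1=C\OS(=O)(=O)C(F)(F)F | intermediate (not isolated)
16 | methyl (5E,7Z,12S,14Z)-10-chloro-12-hydroxy-9-oxoprosta-5,7,10,14-tetraenoate | CCCCC/C=C\C[C@]1(O)C=C(Cl)C(=O)/C1=C\C=C\CCCC(=O)OC | intermediate
17 | methyl (5E,7E,12S,14Z)-10-chloro-12-hydroxy-9-oxoprosta-5,7,10,14-tetraenoate | CCCCC/C=C\C[C@]1(O)C=C(Cl)C(=O)/C1=C/C=C/CCCC(=O)OC | target

## Step count and least certain steps

Total step count: 11. Longest linear sequence: 10 steps (steps 1–8, 10 and 11, from 1 to 17); step 9 is a one-step side branch.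

Step 4 (proposed new method). The likely failure is poor selection between the two enantiotopic enone arms. The tartrate has to tell apart two identical arms from an alkoxide that sits on the symmetry plane of 6. A second failure is over-epoxidation of the remaining arm to the achiral bis-epoxide. The fallback uses known chemistry and sets out from 6. Hydroxyl-directed epoxidation with t-BuOOH and DBU in CH2Cl2 at 0 °C, which is syn-selective for para-quinols, gives racemic material: 7 together with its enantiomer (1R,5R,6S)-5-hydroxy-5-[(2Z)-oct-2-en-1-yl]-7-oxabicyclo[4.1.0]hept-3-en-2-one F1. F1 is removed by preparative chromatography on a chiral stationary phase, and the route is rejoined at 7. The cost is half of the material.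

Step 7 (key step). The likely failure is slow ionisation at the secondary C8, which is flanked by the acyloxy-bearing C12. In that case fluoride capture, a shift of C13 from C12, or a hydride shift from C7 followed by aromatising loss of the ester take over from the acyl shift. The fallback keeps the same bond reorganisation but makes the migrating carbon a better donor, and it sets out from 8.
- Luche reduction (NaBH4, CeCl3·7H2O, MeOH, −78 °C) gives 3-chloro-5-[(2Z)-oct-2-en-1-yl]-7-oxabicyclo[4.1.0]hept-3-ene-2,5-diol F2 (either C9 epimer serves).
- Selective silylation of the secondary hydroxyl (Et3SiCl, imidazole) gives 3-chloro-5-[(2Z)-oct-2-en-1-yl]-2-[(triethylsilyl)oxy]-7-oxabicyclo[4.1.0]hept-3-en-5-ol F3.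
- Trifluoroacetic anhydride and pyridine give its trifluoroacetate, 3-chloro-5-[(2Z)-oct-2-en-1-yl]-2-[(triethylsilyl)oxy]-5-(trifluoroacetoxy)-7-oxabicyclo[4.1.0]hept-3-ene F4.
- The organoaluminium-promoted rearrangement of epoxy silyl ethers to β-silyloxy aldehydes (MeAl(OAr)2, Ar = 4-bromo-2,6-di-tert-butylphenyl, CH2Cl2, −78 °C) moves the silyloxy-bearing C9 from C7 to C8. This gives 3-chloro-5-[(2Z)-oct-2-en-1-yl]-2-[(triethylsilyl)oxy]-5-(trifluoroacetoxy)cyclopent-3-ene-1-carbaldehyde F5.
- HF·pyridine gives 3-chloro-2-hydroxy-5-[(2Z)-oct-2-en-1-yl]-5-(trifluoroacetoxy)cyclopent-3-ene-1-carbaldehyde F6.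
- Dess–Martin periodinane oxidises the C9 carbinol to 10, which enolises, and the route is rejoined at 11.

Step 3. The likely failure is loss of a proton from the C13 methylene, which is both benzylic and allylic, in the oxidised phenol intermediate. This gives an extended quinone methide and rearomatised side-chain oxidation products instead of the quinol. The fallback sets out from 5 and changes the oxidant type. Singlet oxygen, generated from KHSO5 (as 2KHSO5·KHSO4·K2SO4) and NaHCO3 in aqueous MeCN, adds to the phenolate far faster than to a 1,2-dialkyl alkene. It gives 4-hydroperoxy-4-[(2Z)-oct-2-en-1-yl]cyclohexa-2,5-dien-1-one F7, which Me2S reduces to 6.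

Step 5. The likely failure is loss of chemoselectivity: addition of chlorine across the C14=C15 alkene, or opening of the epoxide by the pyridinium chloride that forms. The fallback sets out from 7. Iodination with I2 and pyridine in CH2Cl2 follows the same nucleophile-triggered mechanism and does not touch isolated alkenes. It gives (1S,5S,6R)-5-hydroxy-3-iodo-5-[(2Z)-oct-2-en-1-yl]-7-oxabicyclo[4.1.0]hept-3-en-2-one F8. Halogen exchange with CuCl in DMF at 60–80 °C then returns to 8.

Step 10. The likely failure is loss of the triflate once the ester is gone. Hydroxide, or the C12 alkoxide acting through a six-membered transition state, can cleave the S–O bond and return the enolate, which with a free C12 hydroxyl can open by retro-aldol before oxidative addition occurs. The fallback sets out from 12 and reverses the order of events. Coupling with 14 is run with the ester in place under anhydrous fluoride activation (Pd(PPh3)4, CsF, dioxane, 25 °C) to give methyl (5E,7Z,12S,14Z)-10-chloro-9-oxo-12-(trifluoroacetoxy)prosta-5,7,10,14-tetraenoate F9. KHCO3 in MeOH at 0 °C then removes the trifluoroacetate and returns to 16. The price is a short exposure of an allylic ester to zerovalent palladium.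

Step 11. The likely failure is an equilibrium that does not lie far enough on the 7E side, because the quaternary C12 sits next to the exocyclic alkene. Slow scrambling of the 14Z alkene on long exposure is a second risk. The fallback sets out from 11 and fixes the C7 geometry before the C–C bond is made.
- Oxalyl chloride and catalytic DMF in CH2Cl2 give the vinylogous acid chloride (4S,5E)-2-chloro-5-(chloromethylidene)-4-[(2Z)-oct-2-en-1-yl]-4-(trifluoroacetoxy)cyclopent-2-en-1-one F10. Chloride addition–elimination equilibrates it to the isomer with chlorine anti to the carbonyl.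
- Aqueous K2CO3 in THF at 0 °C gives (4S,5E)-2-chloro-5-(chloromethylidene)-4-hydroxy-4-[(2Z)-oct-2-en-1-yl]cyclopent-2-en-1-one F11, which is not isolated.
- Suzuki–Miyaura coupling with 14 (Pd(PPh3)4, 25 °C) proceeds with retention and rejoins the route directly at 17.

## Further compounds

F1 | step 4 | (1R,5R,6S)-5-hydroxy-5-[(2Z)-oct-2-en-1-yl]-7-oxabicyclo[4.1.0]hept-3-en-2-one | CCCCC/C=C\C[C@@]1(O)C=CC(=O)[C@@H]2O[C@H]12
F2 | step 7 | 3-chloro-5-[(2Z)-oct-2-en-1-yl]-7-oxabicyclo[4.1.0]hept-3-ene-2,5-diol (C1, C5, C6 as in 8; C2 either epimer) | CCCCC/C=C\C[C@]1(O)C=C(Cl)C(O)[C@H]2O[C@@H]12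
F3 | step 7 | 3-chloro-5-[(2Z)-oct-2-en-1-yl]-2-[(triethylsilyl)oxy]-7-oxabicyclo[4.1.0]hept-3-en-5-ol | CCCCC/C=C\C[C@]1(O)C=C(Cl)C(O[Si](CC)(CC)CC)[C@H]2O[C@@H]12
F4 | step 7 | 3-chloro-5-[(2Z)-oct-2-en-1-yl]-2-[(triethylsilyl)oxy]-5-(trifluoroacetoxy)-7-oxabicyclo[4.1.0]hept-3-ene | CCCCC/C=C\C[C@]1(OC(=O)C(F)(F)F)C=C(Cl)C(O[Si](CC)(CC)CC)[C@H]2O[C@@H]12
F5 | step 7 | 3-chloro-5-[(2Z)-oct-2-en-1-yl]-2-[(triethylsilyl)oxy]-5-(trifluoroacetoxy)cyclopent-3-ene-1-carbaldehyde (formyl cis to the ester) | CCCCC/C=C\C[C@]1(OC(=O)C(F)(F)F)C=C(Cl)C(O[Si](CC)(CC)CC)[C@H]1C=O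
F6 | step 7 | 3-chloro-2-hydroxy-5-[(2Z)-oct-2-en-1-yl]-5-(trifluoroacetoxy)cyclopent-3-ene-1-carbaldehyde | CCCCC/C=C\C[C@]1(OC(=O)C(F)(F)F)C=C(Cl)C(O)[C@H]1C=O
F7 | step 3 | 4-hydroperoxy-4-[(2Z)-oct-2-en-1-yl]cyclohexa-2,5-dien-1-one | CCCCC/C=C\CC1(OO)C=CC(=O)C=C1
F8 | step 5 | (1S,5S,6R)-5-hydroxy-3-iodo-5-[(2Z)-oct-2-en-1-yl]-7-oxabicyclo[4.1.0]hept-3-en-2-one | CCCCC/C=C\C[C@]1(O)C=C(I)C(=O)[C@H]2O[C@@H]12
F9 | step 10 | methyl (5E,7Z,12S,14Z)-10-chloro-9-oxo-12-(trifluoroacetoxy)prosta-5,7,10,14-tetraenoate | CCCCC/C=C\C[C@]1(OC(=O)C(F)(F)F)C=C(Cl)C(=O)/C1=C\C=C\CCCC(=O)OC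
F10 | step 11 | (4S,5E)-2-chloro-5-(chloromethylidene)-4-[(2Z)-oct-2-en-1-yl]-4-(trifluoroacetoxy)cyclopent-2-en-1-one | CCCCC/C=C\C[C@]1(OC(=O)C(F)(F)F)C=C(Cl)C(=O)/C1=C/Cl
F11 | step 11 | (4S,5E)-2-chloro-5-(chloromethylidene)-4-hydroxy-4-[(2Z)-oct-2-en-1-yl]cyclopent-2-en-1-one | CCCCC/C=C\C[C@]1(O)C=C(Cl)C(=O)/C1=C/Cl
A1 | alternative 1 | {5-[(2Z)-oct-2-en-1-yl]furan-2-yl}methanol | CCCCC/C=C\Cc1ccc(CO)o1
A2 | alternative 1 | (4R)-4-hydroxy-4-[(2Z)-oct-2-en-1-yl]cyclopent-2-en-1-one | CCCCC/C=C\C[C@]1(O)C=CC(=O)C1
A3 | alternative 2 | 3-[(triethylsilyl)oxy]-5-(trimethylsilyl)-3-[(trimethylsilyl)ethynyl]pent-4-ynal | O=CCC(O[Si](CC)(CC)CC)(C#C[Si](C)(C)C)C#C[Si](C)(C)C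
A4 | alternative 2 | (4R)-4-[(triethylsilyl)oxy]-2-(trimethylsilyl)-4-[(trimethylsilyl)ethynyl]cyclopent-2-en-1-one | C[Si](C)(C)C#C[C@]1(O[Si](CC)(CC)CC)C=C([Si](C)(C)C)C(=O)C1
A5 | alternative 3 | methyl (5E,7E,9R,11Z)-9-[(Z)-2-iodoethenyl]-9-[(triethylsilyl)oxy]heptadeca-5,7,11-trienoate | CCCCC/C=C\C[C@](/C=C/C=C/CCCC(=O)OC)(O[Si](CC)(CC)CC)/C=C\I
A6 | alternative 3 | methyl (5E,7E,12S,14Z)-9-oxo-12-[(triethylsilyl)oxy]prosta-5,7,10,14-tetraenoate | CCCCC/C=C\C[C@]1(O[Si](CC)(CC)CC)C=CC(=O)/C1=C/C=C/CCCC(=O)OC
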